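**Retrosynthetic overview**
1. Target 16 ⇒ heptamethoxyflavone 14 (chelation-directed loss of the 5-O-methyl group) ⇒ flavonol 13 (O-methylation) ⇒ flavone 11 (oxygenation of C3 through the 2,3-epoxide).
2. Ring C of 11 is opened at O1–C2 ⇒ 2'-hydroxychalcone 8 (forward: oxidative oxa-Michael cyclisation).
3. Key C–C disconnection at C2–C3 ⇒ acetophenone 5 + 2,5-dimethoxybenzaldehyde 6 (intermolecular Claisen–Schmidt aldol condensation).
4. 5 ⇒ 3,4,5-trimethoxyphenol 1 (C-acetylation, bromination of the last free C–H, copper-catalysed methoxylation).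
5. Ring order: rings A and B are bought as the arenes 1 and 6. Ring C is the only ring built (step 5).

Assumption: the target has no stereocentre and no configurationally stable axis, so it is achiral and the compound itself is what is made. The only stereochemical features on the way are the E alkene of 8 and the transient racemic centres of 7, 9, 10 and 12, all of which are erased.

**Step 1**
Reactants: 1 3,4,5-trimethoxyphenol
Product: 3 1-(6-hydroxy-2,3,4-trimethoxyphenyl)ethan-1-one, via aryl acetate 2 (not isolated)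
Conditions: Ac2O (1.2 equiv), BF3·OEt2 (3 equiv), 80 °C, 2 h; then H2O
Reagents that add atoms: acetic anhydride CC(=O)OC(C)=O
Why: O-acetylation followed by BF3-promoted Fries rearrangement (Friedel–Crafts C-acylation) puts the acetyl group ortho to the phenol, the two free ring positions being equivalent by symmetry, and gives the chelate-stabilised o-hydroxyketone without forming a stereocentre.

**Step 2**
Reactants: 3 1-(6-hydroxy-2,3,4-trimethoxyphenyl)ethan-1-one
Product: 4 1-(3-bromo-2-hydroxy-4,5,6-trimethoxyphenyl)ethan-1-one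
Conditions: NBS (1.05 equiv), CH2Cl2, 0 °C to rt, 2 h
Reagents that add atoms: N-bromosuccinimide O=C1CCC(=O)N1Br
Why: Electrophilic aromatic bromination can only occur at the single remaining ring C–H, which lies ortho to OH and OMe and reacts far faster than the ketone α-position.

**Step 3**
Reactants: 4 1-(3-bromo-2-hydroxy-4,5,6-trimethoxyphenyl)ethan-1-one
Product: 5 1-(2-hydroxy-3,4,5,6-tetramethoxyphenyl)ethan-1-one
Conditions: NaOMe (30% in MeOH, 8 equiv), CuBr (0.2 equiv), DMF, 110 °C, N2, 4 h; then 2 M HCl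
Reagents that add atoms: sodium methoxide C[O-].[Na+]
Why: Ullmann-type copper-catalysed methoxylation of an aryl bromide tolerates an ortho phenoxide, as in the conversion of 5-bromovanillin into syringaldehyde, and the phenoxide form keeps the acetyl group from self-condensing.

**Step 4**
Reactants: 5 1-(2-hydroxy-3,4,5,6-tetramethoxyphenyl)ethan-1-one; 6 2,5-dimethoxybenzaldehyde
Product: 8 (E)-3-(2,5-dimethoxyphenyl)-1-(2-hydroxy-3,4,5,6-tetramethoxyphenyl)prop-2-en-1-one, via aldol adduct 7 (not isolated)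
Conditions: KOH (50% aq., 10 equiv), EtOH, rt, 36 h; then 2 M HCl, 0 °C
Reagents that add atoms: none
Why: In this Claisen–Schmidt crossed aldol condensation the only enolisable partner (5) adds to the non-enolisable aldehyde 6, and E1cB dehydration of racemic 7 gives the conjugated E enone under thermodynamic control, while any flavanone formed on acidification converges in step 5.

**Step 5**
Reactants: 8 (E)-3-(2,5-dimethoxyphenyl)-1-(2-hydroxy-3,4,5,6-tetramethoxyphenyl)prop-2-en-1-one
Product: 11 2-(2,5-dimethoxyphenyl)-5,6,7,8-tetramethoxy-4H-chromen-4-one, via flavanone 9 (not isolated), via 3-iodoflavanone 10 (not isolated)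
Conditions: I2 (0.1 equiv), DMSO, 125 °C, 3 h; aq. Na2S2O3 wash
Reagents that add atoms: none
Why: The I2/DMSO oxidative cyclisation of a 2'-hydroxychalcone runs by intramolecular oxa-Michael addition, α-iodination and HI elimination with DMSO re-oxidising HI, and it avoids the aurone problem that 6'-methoxychalcones show under alkaline peroxide, the transient stereocentres being lost on aromatisation of ring C.

**Step 6**
Reactants: 11 2-(2,5-dimethoxyphenyl)-5,6,7,8-tetramethoxy-4H-chromen-4-one
Product: 13 2-(2,5-dimethoxyphenyl)-3-hydroxy-5,6,7,8-tetramethoxy-4H-chromen-4-one, via flavone 2,3-epoxide 12 (not isolated)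
Conditions: DMDO (ca. 0.07 M in acetone, pre-distilled from acetone/2KHSO5·KHSO4·K2SO4/NaHCO3, 2.5 equiv), CH2Cl2, 0 °C to rt, dark, 16 h; then p-TsOH·H2O (0.1 equiv), CH2Cl2, rt
Reagents that add atoms: dimethyldioxirane CC1(C)OO1
Why: Neutral dioxirane epoxidation of the enol-ether-like C2=C3 bond gives the racemic cis-fused epoxide, whose acid-catalysed opening to the C2 oxocarbenium ion and loss of H-3 isomerises it to the flavonol and erases both transient stereocentres.

**Step 7**
Reactants: 13 2-(2,5-dimethoxyphenyl)-3-hydroxy-5,6,7,8-tetramethoxy-4H-chromen-4-one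
Product: 14 2-(2,5-dimethoxyphenyl)-3,5,6,7,8-pentamethoxy-4H-chromen-4-one
Conditions: MeI (2 equiv), K2CO3 (3 equiv), acetone, reflux, 8 h
Reagents that add atoms: iodomethane CI
Why: Williamson ether synthesis on the only free, acidic enolic OH of the molecule leaves no competing nucleophilic site.

**Step 8**
Reactants: 14 2-(2,5-dimethoxyphenyl)-3,5,6,7,8-pentamethoxy-4H-chromen-4-one
Product: 16 grantioidinin (2-(2,5-dimethoxyphenyl)-5-hydroxy-3,6,7,8-tetramethoxy-4H-chromen-4-one), via boron chelate 15 (not isolated)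
Conditions: BCl3 (1 M in CH2Cl2, 1.2 equiv), CH2Cl2, −78 °C to 0 °C, 1.5 h; then H2O
Reagents that add atoms: none
Why: In this chelation-directed Lewis-acid ether cleavage BCl3 bridges C4=O and the peri 5-OMe in a six-membered chelate so that chloride removes that methyl group selectively, whereas the 3-OMe would need a strained five-membered chelate and the other five methoxy groups cannot chelate.

**Compound list**
1 | 3,4,5-trimethoxyphenol | COc1cc(O)cc(OC)c1OC | starting material
2 | 3,4,5-trimethoxyphenyl acetate (aryl acetate, not isolated) | COc1cc(OC(C)=O)cc(OC)c1OC | intermediate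
3 | 1-(6-hydroxy-2,3,4-trimethoxyphenyl)ethan-1-one | CC(=O)c1c(O)cc(OC)c(OC)c1OC | intermediate
4 | 1-(3-bromo-2-hydroxy-4,5,6-trimethoxyphenyl)ethan-1-one | CC(=O)c1c(O)c(Br)c(OC)c(OC)c1OC | intermediate
5 | 1-(2-hydroxy-3,4,5,6-tetramethoxyphenyl)ethan-1-one | CC(=O)c1c(O)c(OC)c(OC)c(OC)c1OC | intermediate
6 | 2,5-dimethoxybenzaldehyde | COc1ccc(OC)c(C=O)c1 | starting material
7 | 3-(2,5-dimethoxyphenyl)-3-hydroxy-1-(2-hydroxy-3,4,5,6-tetramethoxyphenyl)propan-1-one (aldol adduct, racemic, not isolated) | COc1ccc(OC)c(C(O)CC(=O)c2c(O)c(OC)c(OC)c(OC)c2OC)c1 | intermediate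
8 | (E)-3-(2,5-dimethoxyphenyl)-1-(2-hydroxy-3,4,5,6-tetramethoxyphenyl)prop-2-en-1-one (chalcone) | COc1ccc(OC)c(/C=C/C(=O)c2c(O)c(OC)c(OC)c(OC)c2OC)c1 | intermediate
9 | 2-(2,5-dimethoxyphenyl)-5,6,7,8-tetramethoxychroman-4-one (flavanone, racemic, not isolated) | COc1ccc(OC)c(C2CC(=O)c3c(OC)c(OC)c(OC)c(OC)c3O2)c1 | intermediate
10 | 2-(2,5-dimethoxyphenyl)-3-iodo-5,6,7,8-tetramethoxychroman-4-one (3-iodoflavanone, racemic diastereomer mixture, not isolated) | COc1ccc(OC)c(C2Oc3c(OC)c(OC)c(OC)c(OC)c3C(=O)C2I)c1 | intermediate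
11 | 2-(2,5-dimethoxyphenyl)-5,6,7,8-tetramethoxy-4H-chromen-4-one (flavone) | COc1ccc(OC)c(-c2cc(=O)c3c(OC)c(OC)c(OC)c(OC)c3o2)c1 | intermediate
12 | 2,3-epoxy-2-(2,5-dimethoxyphenyl)-5,6,7,8-tetramethoxychroman-4-one (flavone 2,3-epoxide, cis-fused, racemic, one enantiomer drawn, not isolated) | COc1ccc(OC)c([C@]23O[C@H]2C(=O)c2c(OC)c(OC)c(OC)c(OC)c2O3)c1 | intermediate
13 | 2-(2,5-dimethoxyphenyl)-3-hydroxy-5,6,7,8-tetramethoxy-4H-chromen-4-one (flavonol) | COc1ccc(OC)c(-c2oc3c(OC)c(OC)c(OC)c(OC)c3c(=O)c2O)c1 | intermediate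
14 | 2-(2,5-dimethoxyphenyl)-3,5,6,7,8-pentamethoxy-4H-chromen-4-one | COc1ccc(OC)c(-c2oc3c(OC)c(OC)c(OC)c(OC)c3c(=O)c2OC)c1 | intermediate
15 | 5-(dichloroboryloxy)-2-(2,5-dimethoxyphenyl)-3,6,7,8-tetramethoxy-4H-chromen-4-one (boron chelate, not isolated) | COc1ccc(OC)c(-c2oc3c(OC)c(OC)c(OC)c(OB(Cl)Cl)c3c(=O)c2OC)c1 | intermediate
16 | grantioidinin, 2-(2,5-dimethoxyphenyl)-5-hydroxy-3,6,7,8-tetramethoxy-4H-chromen-4-one (achiral) | COc1ccc(OC)c(-c2oc3c(OC)c(OC)c(OC)c(O)c3c(=O)c2OC)c1 | target

**Totals**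
Total step count: 8. Longest linear sequence: 8 steps (1 to 16). Aldehyde 6 is used as bought and enters at step 4.

**Three steps most likely to fail**

Step 3 (copper-catalysed methoxylation; the risk is hydrodebromination back to 3 or a stalled reaction). This fallback sets out from 1 and comes back at 5. It installs the fifth oxygen by formylation and Baeyer–Villiger oxidation instead of C–Br substitution, and it introduces the acetyl group last.
- Methylation of 1 (MeI, K2CO3, acetone) gives 1,2,3,5-tetramethoxybenzene F1.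
- Vilsmeier–Haack formylation (POCl3, DMF) at one of the two equivalent free positions passes through (2,3,4,6-tetramethoxybenzylidene)dimethylammonium chloride F2. Aqueous NaOAc hydrolyses it to 2,3,4,6-tetramethoxybenzaldehyde F3.
- mCPBA in CH2Cl2 gives 2,3,4,6-tetramethoxyphenyl formate F4. Aqueous NaOH/MeOH followed by HCl gives 2,3,4,6-tetramethoxyphenol F5.
- A second methylation gives pentamethoxybenzene F6.
- Friedel–Crafts acetylation (AcCl, AlCl3, CH2Cl2, 0 °C to rt) at the only free position gives 2,3,4,5,6-pentamethoxyacetophenone F7. In the same flask F7 loses one of its two equivalent ortho methyl groups by chelation-assisted cleavage and becomes 5.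

Step 6 (DMDO oxidation; the risk is over-oxidation of the electron-rich rings or incomplete conversion). This fallback sets out from 11 and comes back at 13. It replaces oxygen transfer to the alkene by C–H metalation, borylation and oxidation.
- LiN(iPr)2 in THF at −78 °C removes H-3 to give the 3-lithioflavone F8.
- B(OMe)3 traps it as lithium (flavon-3-yl)trimethoxyborate F9.
- H2O2/AcOH at 0 °C to rt converts the C–B bond into the C–OH bond of 13.

Step 8 (selective demethylation; the risk is competing cleavage of the 3-OMe). This fallback sets out from 13 and comes back at 16. It reverses the order of the last two operations, so that no 3-OMe is present when the Lewis acid is used.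
- Flavonol 13 with BCl3 (2.5 equiv, CH2Cl2, −78 °C to 0 °C) gives the 3,5-bis(dichloroboryloxy)flavone F10. Water hydrolyses it to 3,5-dihydroxy-6,7,8,2',5'-pentamethoxyflavone F11.
- MeI (1.05 equiv) and K2CO3 (1.1 equiv) in acetone at rt then alkylate only the 3-OH, because the 5-OH is locked in a hydrogen bond to C4=O. The product is 16.

**Further compounds**
F1 | step 3 | 1,2,3,5-tetramethoxybenzene | COc1cc(OC)c(OC)c(OC)c1
F2 | step 3 | (2,3,4,6-tetramethoxybenzylidene)dimethylammonium chloride | COc1cc(OC)c(OC)c(OC)c1C=[N+](C)C.[Cl-]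
F3 | step 3 | 2,3,4,6-tetramethoxybenzaldehyde | COc1cc(OC)c(OC)c(OC)c1C=O
F4 | step 3 | 2,3,4,6-tetramethoxyphenyl formate | COc1cc(OC)c(OC)c(OC)c1OC=O
F5 | step 3 | 2,3,4,6-tetramethoxyphenol | COc1cc(OC)c(OC)c(OC)c1O
F6 | step 3 | pentamethoxybenzene | COc1cc(OC)c(OC)c(OC)c1OC
F7 | step 3 | 2,3,4,5,6-pentamethoxyacetophenone | CC(=O)c1c(OC)c(OC)c(OC)c(OC)c1OC
F8 | step 6 | 3-lithio-2-(2,5-dimethoxyphenyl)-5,6,7,8-tetramethoxy-4H-chromen-4-one | COc1ccc(OC)c(-c2oc3c(OC)c(OC)c(OC)c(OC)c3c(=O)c2[Li])c1
F9 | step 6 | lithium [2-(2,5-dimethoxyphenyl)-5,6,7,8-tetramethoxy-4-oxo-4H-chromen-3-yl]trimethoxyborate | [Li+].COc1ccc(OC)c(-c2oc3c(OC)c(OC)c(OC)c(OC)c3c(=O)c2[B-](OC)(OC)OC)c1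
F10 | step 8 | 3,5-bis(dichloroboryloxy)-2-(2,5-dimethoxyphenyl)-6,7,8-trimethoxy-4H-chromen-4-one | COc1ccc(OC)c(-c2oc3c(OC)c(OC)c(OC)c(OB(Cl)Cl)c3c(=O)c2OB(Cl)Cl)c1
F11 | step 8 | 3,5-dihydroxy-2-(2,5-dimethoxyphenyl)-6,7,8-trimethoxy-4H-chromen-4-one | COc1ccc(OC)c(-c2oc3c(OC)c(OC)c(OC)c(O)c3c(=O)c2O)c1
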